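**Plan**
- Locants: each heterocycle is N1, C2 (methyl), C3 (ester oxygen), C6 (chain); a marks imine ring A, b marks amine ring B; C1' to C8' run from C6 to the chain carbonyl.
- Cuts, in order: the C2a=N1a imine (back to a Boc-amino ketone); C1'a–C2'a (as an alkene, by ring-closing metathesis); the esters O3b–C8'a and O3a–C8'b; C1'b–C2'b (cross-metathesis); N1b–C2b of ring B (reductive amination).
- Enabling feature: C6a carries nitrogen beside the unfunctionalised C1'a–C2'a bond, so with that bond as an alkene C6a is the α-carbon of L-glutamic acid in the form of an allylic carbamate, and the 26-membered ring can be closed there, remote from both esters.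
- Forward: methyl N-Boc-L-pyroglutamate gives one enyne building block that is used twice; ring B is made first, the two esters are then joined, the C2a ketone is unveiled, metathesis closes the macrocycle, and ring A closes last as the imine.
- Stereochemistry: C6a and C6b come from L-glutamic acid; C3a and C3b from a catalyst-controlled Noyori transfer hydrogenation of an ynone; C2b from hydrogenation of the ring B imine anti to the C3b and C6b substituents.

Key step: step 16

Remark: methyl N-Boc-L-pyroglutamate, the commercial lactam of L-glutamic acid, is taken as the glutamate source; the alkenes made by metathesis (13, 22) are drawn E, and either geometry serves because both are hydrogenated.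

**Step 1**
Reactants: 1 methyl (S)-1-(tert-butoxycarbonyl)-5-oxopyrrolidine-2-carboxylate; 2 trimethylsilylacetylene
Product: 3 methyl (S)-2-[(tert-butoxycarbonyl)amino]-5-oxo-7-(trimethylsilyl)hept-6-ynoate
Conditions: 2, n-BuLi, THF, −78 °C; then 1, THF, −78 °C
Reagents that add atoms: none
Why: The lithium acetylide adds to the imide-like lactam carbonyl, the most electrophilic one, and the tetrahedral intermediate opens to the N-Boc amino ynone (acylation of an acetylide by an N-acyl lactam), leaving the ester and the α-stereocentre untouched at low temperature.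

**Step 2**
Reactants: 3 methyl (S)-2-[(tert-butoxycarbonyl)amino]-5-oxo-7-(trimethylsilyl)hept-6-ynoate
Product: 4 methyl (2S,5S)-2-[(tert-butoxycarbonyl)amino]-5-hydroxy-7-(trimethylsilyl)hept-6-ynoate
Conditions: Ru[(S,S)-TsNCHPhCHPhNH](p-cymene) (2 mol %), i-PrOH, rt
Reagents that add atoms: none
Why: Noyori asymmetric transfer hydrogenation of an α,β-acetylenic ketone, in which the (S,S)-ligated ruthenium hydride should deliver hydride to one carbonyl face under catalyst control and set the (S)-carbinol that becomes C3a and C3b, the remote C2 centre, alkyne, ester and carbamate being spectators.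

**Step 3**
Reactants: 4 methyl (2S,5S)-2-[(tert-butoxycarbonyl)amino]-5-hydroxy-7-(trimethylsilyl)hept-6-ynoate
Product: 5 methyl (2S,5S)-2-[(tert-butoxycarbonyl)amino]-5-[(tert-butyldiphenylsilyl)oxy]-7-(trimethylsilyl)hept-6-ynoate
Conditions: TBDPSCl, imidazole, DMF, rt
Reagents that add atoms: tert-butyl(chloro)diphenylsilane, CC(C)(C)[Si](Cl)(c1ccccc1)c1ccccc1
Why: Imidazole-promoted silylation of a secondary alcohol, the TBDPS ether being chosen because it has to survive hydride, ylide, trifluoroacetic acid and hydrogenation later on.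

**Step 4**
Reactants: 5 methyl (2S,5S)-2-[(tert-butoxycarbonyl)amino]-5-[(tert-butyldiphenylsilyl)oxy]-7-(trimethylsilyl)hept-6-ynoate
Product: 7 tert-butyl N-[(3S,6S)-6-[(tert-butyldiphenylsilyl)oxy]-8-(trimethylsilyl)oct-1-en-7-yn-3-yl]carbamate, via Boc-amino aldehyde 6 (not isolated)
Conditions: i-Bu2AlH (2.2 equiv), toluene, −78 °C; then Ph3P=CH2 (from Ph3PCH3Br and KN(SiMe3)2 in THF), −78 °C to rt
Reagents that add atoms: methyltriphenylphosphonium bromide (as its ylide), C[P+](c1ccccc1)(c1ccccc1)c1ccccc1.[Br-]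
Why: One-pot reduction and Wittig methylenation of an N-Boc α-amino ester, in which the aluminium hemiacetal releases the aldehyde only as the ylide consumes it, so the fragile α-amino aldehyde should not epimerise and the glutamate centre (later C6a and C6b) is carried over unchanged.

**Step 5**
Reactants: 7 tert-butyl N-[(3S,6S)-6-[(tert-butyldiphenylsilyl)oxy]-8-(trimethylsilyl)oct-1-en-7-yn-3-yl]carbamate
Product: 8 tert-butyl N-[(3S,6S)-6-[(tert-butyldiphenylsilyl)oxy]oct-1-en-7-yn-3-yl]carbamate
Conditions: K2CO3 (0.2 equiv), MeOH, rt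
Reagents that add atoms: none
Why: Base-catalysed methanolysis of the alkynyl C–Si bond (protodesilylation), which leaves the silyl ether, the carbamate and the alkene alone.

**Step 6**
Reactants: 8 tert-butyl N-[(3S,6S)-6-[(tert-butyldiphenylsilyl)oxy]oct-1-en-7-yn-3-yl]carbamate
Product: 9 tert-butyl N-[(3S,6S)-6-hydroxyoct-1-en-7-yn-3-yl]carbamate
Conditions: Bu4NF, THF, 0 °C to rt
Reagents that add atoms: none
Why: Fluoride cleavage of the silyl ether, driven by Si–F bond formation, frees the propargylic alcohol of the ring A unit without touching carbamate, alkene or alkyne.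

**Step 7**
Reactants: 8 tert-butyl N-[(3S,6S)-6-[(tert-butyldiphenylsilyl)oxy]oct-1-en-7-yn-3-yl]carbamate
Product: 10 tert-butyl N-[(3S,6S)-6-[(tert-butyldiphenylsilyl)oxy]-7-oxooct-1-en-3-yl]carbamate
Conditions: Ph3PAuNTf2 (5 mol %), MeOH/H2O (10:1), 50 °C
Reagents that add atoms: water, O
Why: Gold-catalysed Markovnikov hydration of a terminal alkyne (π-activation, attack of the oxygen nucleophile at the internal carbon, protodeauration and tautomerisation) should give the methyl ketone with the isolated alkene, carbamate and silyl ether as spectators and no bond to the stereocentre broken.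

**Step 8**
Reactants: 11 oct-7-enoic acid
Product: 12 benzyl oct-7-enoate
Conditions: BnBr, K2CO3, DMF, rt
Reagents that add atoms: benzyl bromide, BrCc1ccccc1
Why: SN2 O-alkylation of the carboxylate gives a benzyl ester that the later hydrogenation removes without an extra operation.

**Step 9**
Reactants: 10 tert-butyl N-[(3S,6S)-6-[(tert-butyldiphenylsilyl)oxy]-7-oxooct-1-en-3-yl]carbamate; 12 benzyl oct-7-enoate
Product: 13 benzyl (7E,9S,12S)-9-[(tert-butoxycarbonyl)amino]-12-[(tert-butyldiphenylsilyl)oxy]-13-oxotetradec-7-enoate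
Conditions: 12 (3 equiv), second-generation Grubbs catalyst RuCl2(=CHPh)(PCy3)(H2IMes) (5 mol %), CH2Cl2, 40 °C
Reagents that add atoms: none
Why: Olefin cross-metathesis between a fast terminal alkene used in excess and the slower branched allylic carbamate alkene should favour the cross product and builds the whole C1'b to C8'b chain in one operation.

**Step 10**
Reactants: 13 benzyl (7E,9S,12S)-9-[(tert-butoxycarbonyl)amino]-12-[(tert-butyldiphenylsilyl)oxy]-13-oxotetradec-7-enoate
Product: 16 8-[(2R,5S,6S)-5-[(tert-butyldiphenylsilyl)oxy]-6-methylpiperidin-2-yl]octanoic acid, via amino ketone 14 (not isolated), via cyclic imine 15 (not isolated)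
Conditions: TFA/CH2Cl2 (1:4), 0 °C to rt; concentrate; then H2 (1 atm), 10% Pd/C, MeOH, rt
Reagents that add atoms: none
Why: Acidolysis of the Boc group frees the C6b amine, which condenses with the C2b ketone to the six-membered imine, and catalytic hydrogenation (intramolecular reductive amination) should add hydrogen to C2b from the face opposite the pseudo-axial C3b silyloxy group and the C6b chain, setting C2b as S (all-cis ring B), while the same catalyst saturates C1'b=C2'b and cleaves the benzyl ester.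

**Step 11**
Reactants: 16 8-[(2R,5S,6S)-5-[(tert-butyldiphenylsilyl)oxy]-6-methylpiperidin-2-yl]octanoic acid
Product: 17 8-[(2R,5S,6S)-1-(tert-butoxycarbonyl)-5-[(tert-butyldiphenylsilyl)oxy]-6-methylpiperidin-2-yl]octanoic acid
Conditions: Boc2O (3 equiv), NaHCO3, 1,4-dioxane/H2O, 60 °C
Reagents that add atoms: di-tert-butyl dicarbonate, CC(C)(C)OC(=O)OC(=O)OC(C)(C)C
Why: Carbamoylation of the secondary amine, with excess reagent and warming to offset the flanked 2,6-cis-disubstituted nitrogen, masks ring B for the acylations and for the gold and ruthenium catalysis ahead.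

**Step 12**
Reactants: 17 8-[(2R,5S,6S)-1-(tert-butoxycarbonyl)-5-[(tert-butyldiphenylsilyl)oxy]-6-methylpiperidin-2-yl]octanoic acid; 9 tert-butyl N-[(3S,6S)-6-hydroxyoct-1-en-7-yn-3-yl]carbamate
Product: 18 (3S,6S)-6-[(tert-butoxycarbonyl)amino]oct-7-en-1-yn-3-yl 8-[(2R,5S,6S)-1-(tert-butoxycarbonyl)-5-[(tert-butyldiphenylsilyl)oxy]-6-methylpiperidin-2-yl]octanoate
Conditions: DIC, DMAP (0.2 equiv), CH2Cl2, 0 °C to rt
Reagents that add atoms: none
Why: Steglich esterification (carbodiimide activation, DMAP acyl transfer) of an unhindered chain acid with a secondary propargylic alcohol forms the O3a–C8'b ester with the C3a–O bond intact, so the carbinol configuration is retained.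

**Step 13**
Reactants: 18 (3S,6S)-6-[(tert-butoxycarbonyl)amino]oct-7-en-1-yn-3-yl 8-[(2R,5S,6S)-1-(tert-butoxycarbonyl)-5-[(tert-butyldiphenylsilyl)oxy]-6-methylpiperidin-2-yl]octanoate
Product: 19 (3S,6S)-6-[(tert-butoxycarbonyl)amino]oct-7-en-1-yn-3-yl 8-[(2R,5S,6S)-1-(tert-butoxycarbonyl)-5-hydroxy-6-methylpiperidin-2-yl]octanoate
Conditions: Bu4NF, AcOH, THF, rt
Reagents that add atoms: none
Why: Fluoride desilylation buffered with acetic acid should remove the TBDPS ether without ester cleavage or acyl migration and leaves both Boc groups, the alkyne and the alkene intact.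

**Step 14**
Reactants: 19 (3S,6S)-6-[(tert-butoxycarbonyl)amino]oct-7-en-1-yn-3-yl 8-[(2R,5S,6S)-1-(tert-butoxycarbonyl)-5-hydroxy-6-methylpiperidin-2-yl]octanoate; 11 oct-7-enoic acid
Product: 20 (3S,6S)-6-[(tert-butoxycarbonyl)amino]oct-7-en-1-yn-3-yl 8-[(2R,5S,6S)-1-(tert-butoxycarbonyl)-6-methyl-5-(oct-7-enoyloxy)piperidin-2-yl]octanoate
Conditions: 11 (3 equiv), DIC, DMAP (1 equiv), CH2Cl2, rt
Reagents that add atoms: none
Why: Steglich esterification of the hindered O3b alcohol with excess acid and stoichiometric DMAP installs the oct-7-enoate that carries the second metathesis alkene.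

**Step 15**
Reactants: 20 (3S,6S)-6-[(tert-butoxycarbonyl)amino]oct-7-en-1-yn-3-yl 8-[(2R,5S,6S)-1-(tert-butoxycarbonyl)-6-methyl-5-(oct-7-enoyloxy)piperidin-2-yl]octanoate
Product: 21 (3S,6S)-6-[(tert-butoxycarbonyl)amino]-2-oxooct-7-en-3-yl 8-[(2R,5S,6S)-1-(tert-butoxycarbonyl)-6-methyl-5-(oct-7-enoyloxy)piperidin-2-yl]octanoate
Conditions: Ph3PAuCl (5 mol %), AgSbF6 (5 mol %), 1,4-dioxane/H2O (20:1), rt
Reagents that add atoms: water, O
Why: Gold-catalysed hydration of a terminal propargylic ester with anchimeric assistance, in which the ester carbonyl attacks the activated alkyne 5-exo-dig, water opens the dioxolenium ion and protodeauration gives the α-acyloxy methyl ketone with Markovnikov control, the acyl group staying on O3a and the C3a–O bond never breaking.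

**Step 16**
Reactants: 21 (3S,6S)-6-[(tert-butoxycarbonyl)amino]-2-oxooct-7-en-3-yl 8-[(2R,5S,6S)-1-(tert-butoxycarbonyl)-6-methyl-5-(oct-7-enoyloxy)piperidin-2-yl]octanoate
Product: 22 the 26-membered di-Boc diolide with an (E)-C1'a=C2'a alkene [(3S,6S)a; (2S,3S,6R)b; C2a an acetyl ketone; C6a an allylic NHBoc; ring B N-Boc]
Conditions: second-generation Grubbs catalyst RuCl2(=CHPh)(PCy3)(H2IMes) (10 mol %, two portions), CH2Cl2 (1 mM), 40 °C, argon purge
Reagents that add atoms: none
Why: Ring-closing olefin metathesis by the Chauvin mechanism: the ruthenium benzylidene exchanges onto the unhindered oct-7-enoate alkene, the new alkylidene undergoes [2+2] cycloaddition with the C6a vinyl group, and cycloreversion of the ruthenacyclobutane expels ethene and forms C1'a=C2'a. The closest known reaction type is macrocyclic ring-closing metathesis of ester-linked α,ω-dienes that carry an allylic carbamate. The 26-membered ring closes in the endo mode usual for macrocyclic metathesis, with both alkene carbons in the ring, and the two s-trans esters and ring B limit the freedom of the chain. No stereocentre is formed and the five already present lie outside the reacting atoms, while the alkene geometry is of no consequence because hydrogenation follows. The step needs ring closure to win over chain growth and the two unlike alkenes to pair; millimolar dilution with loss of ethene should secure the first, and the reactivity gap between the fast terminal alkene and the slow branched allylic carbamate alkene the second, with ketone, esters and carbamates inert to the catalyst.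

**Step 17**
Reactants: 22 the 26-membered di-Boc diolide with an (E)-C1'a=C2'a alkene
Product: 23 the saturated 26-membered di-Boc diolide [(3S,6R)a; (2S,3S,6R)b; C2a an acetyl ketone; C6a an NHBoc; ring B N-Boc]
Conditions: H2 (1 atm), 10% Pd/C, EtOAc, rt
Reagents that add atoms: none
Why: Heterogeneous catalytic hydrogenation saturates the disubstituted alkene under conditions that do not reduce the ketone, the esters or the Boc groups, and C6a changes descriptor only because the chain loses priority.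

**Step 18**
Reactants: 23 the saturated 26-membered di-Boc diolide
Product: 25 the target, the 26-membered diolide with imine ring A (3S,6R) and piperidine ring B (2S,3S,6R), via diamino ketone 24 (not isolated)
Conditions: TFA/CH2Cl2 (1:4), 0 °C; then aq NaHCO3, CH2Cl2, rt
Reagents that add atoms: none
Why: Acidolysis of both Boc groups followed by neutralisation frees the primary C6a amine, which condenses intramolecularly with the C2a ketone to the six-membered imine of ring A, a closure favoured over any reaction of the hindered secondary amine of ring B.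

**Compound list**
1 | methyl (S)-1-(tert-butoxycarbonyl)-5-oxopyrrolidine-2-carboxylate (methyl N-Boc-L-pyroglutamate) | COC(=O)[C@@H]1CCC(=O)N1C(=O)OC(C)(C)C | starting material
2 | trimethylsilylacetylene | C#C[Si](C)(C)C | starting material
3 | methyl (S)-2-[(tert-butoxycarbonyl)amino]-5-oxo-7-(trimethylsilyl)hept-6-ynoate | COC(=O)[C@H](CCC(=O)C#C[Si](C)(C)C)NC(=O)OC(C)(C)C | intermediate
4 | methyl (2S,5S)-2-[(tert-butoxycarbonyl)amino]-5-hydroxy-7-(trimethylsilyl)hept-6-ynoate | COC(=O)[C@H](CC[C@H](O)C#C[Si](C)(C)C)NC(=O)OC(C)(C)C | intermediate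
5 | methyl (2S,5S)-2-[(tert-butoxycarbonyl)amino]-5-[(tert-butyldiphenylsilyl)oxy]-7-(trimethylsilyl)hept-6-ynoate | COC(=O)[C@H](CC[C@H](O[Si](c1ccccc1)(c1ccccc1)C(C)(C)C)C#C[Si](C)(C)C)NC(=O)OC(C)(C)C | intermediate
6 | tert-butyl N-[(2S,5S)-5-[(tert-butyldiphenylsilyl)oxy]-1-oxo-7-(trimethylsilyl)hept-6-yn-2-yl]carbamate (not isolated) | O=C[C@H](CC[C@H](O[Si](c1ccccc1)(c1ccccc1)C(C)(C)C)C#C[Si](C)(C)C)NC(=O)OC(C)(C)C | intermediate
7 | tert-butyl N-[(3S,6S)-6-[(tert-butyldiphenylsilyl)oxy]-8-(trimethylsilyl)oct-1-en-7-yn-3-yl]carbamate | C=C[C@H](CC[C@H](O[Si](c1ccccc1)(c1ccccc1)C(C)(C)C)C#C[Si](C)(C)C)NC(=O)OC(C)(C)C | intermediate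
8 | tert-butyl N-[(3S,6S)-6-[(tert-butyldiphenylsilyl)oxy]oct-1-en-7-yn-3-yl]carbamate | C=C[C@H](CC[C@H](O[Si](c1ccccc1)(c1ccccc1)C(C)(C)C)C#C)NC(=O)OC(C)(C)C | intermediate
9 | tert-butyl N-[(3S,6S)-6-hydroxyoct-1-en-7-yn-3-yl]carbamate | C=C[C@H](CC[C@H](O)C#C)NC(=O)OC(C)(C)C | intermediate
10 | tert-butyl N-[(3S,6S)-6-[(tert-butyldiphenylsilyl)oxy]-7-oxooct-1-en-3-yl]carbamate | C=C[C@H](CC[C@H](O[Si](c1ccccc1)(c1ccccc1)C(C)(C)C)C(C)=O)NC(=O)OC(C)(C)C | intermediate
11 | oct-7-enoic acid | C=CCCCCCC(=O)O | starting material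
12 | benzyl oct-7-enoate | C=CCCCCCC(=O)OCc1ccccc1 | intermediate
13 | benzyl (7E,9S,12S)-9-[(tert-butoxycarbonyl)amino]-12-[(tert-butyldiphenylsilyl)oxy]-13-oxotetradec-7-enoate | O=C(OCc1ccccc1)CCCCC/C=C/[C@H](CC[C@H](O[Si](c1ccccc1)(c1ccccc1)C(C)(C)C)C(C)=O)NC(=O)OC(C)(C)C | intermediate
14 | benzyl (7E,9S,12S)-9-amino-12-[(tert-butyldiphenylsilyl)oxy]-13-oxotetradec-7-enoate (not isolated) | O=C(OCc1ccccc1)CCCCC/C=C/[C@@H](N)CC[C@H](O[Si](c1ccccc1)(c1ccccc1)C(C)(C)C)C(C)=O | intermediate
15 | benzyl (7E)-8-[(2S,5S)-5-[(tert-butyldiphenylsilyl)oxy]-6-methyl-2,3,4,5-tetrahydropyridin-2-yl]oct-7-enoate (not isolated) | CC1=N[C@H](/C=C/CCCCCC(=O)OCc2ccccc2)CC[C@@H]1O[Si](c1ccccc1)(c1ccccc1)C(C)(C)C | intermediate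
16 | 8-[(2R,5S,6S)-5-[(tert-butyldiphenylsilyl)oxy]-6-methylpiperidin-2-yl]octanoic acid | CC(C)(C)[Si](c1ccccc1)(c1ccccc1)O[C@H]1CC[C@@H](CCCCCCCC(=O)O)N[C@H]1C | intermediate
17 | 8-[(2R,5S,6S)-1-(tert-butoxycarbonyl)-5-[(tert-butyldiphenylsilyl)oxy]-6-methylpiperidin-2-yl]octanoic acid | CC(C)(C)[Si](c1ccccc1)(c1ccccc1)O[C@H]1CC[C@@H](CCCCCCCC(=O)O)N(C(=O)OC(C)(C)C)[C@H]1C | intermediate
18 | (3S,6S)-6-[(tert-butoxycarbonyl)amino]oct-7-en-1-yn-3-yl 8-[(2R,5S,6S)-1-(tert-butoxycarbonyl)-5-[(tert-butyldiphenylsilyl)oxy]-6-methylpiperidin-2-yl]octanoate | CC(C)(C)[Si](c1ccccc1)(c1ccccc1)O[C@H]1CC[C@@H](CCCCCCCC(=O)O[C@H](C#C)CC[C@H](NC(=O)OC(C)(C)C)C=C)N(C(=O)OC(C)(C)C)[C@H]1C | intermediate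
19 | (3S,6S)-6-[(tert-butoxycarbonyl)amino]oct-7-en-1-yn-3-yl 8-[(2R,5S,6S)-1-(tert-butoxycarbonyl)-5-hydroxy-6-methylpiperidin-2-yl]octanoate | O[C@H]1CC[C@@H](CCCCCCCC(=O)O[C@H](C#C)CC[C@H](NC(=O)OC(C)(C)C)C=C)N(C(=O)OC(C)(C)C)[C@H]1C | intermediate
20 | (3S,6S)-6-[(tert-butoxycarbonyl)amino]oct-7-en-1-yn-3-yl 8-[(2R,5S,6S)-1-(tert-butoxycarbonyl)-6-methyl-5-(oct-7-enoyloxy)piperidin-2-yl]octanoate | C=CCCCCCC(=O)O[C@H]1CC[C@@H](CCCCCCCC(=O)O[C@H](C#C)CC[C@H](NC(=O)OC(C)(C)C)C=C)N(C(=O)OC(C)(C)C)[C@H]1C | intermediate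
21 | (3S,6S)-6-[(tert-butoxycarbonyl)amino]-2-oxooct-7-en-3-yl 8-[(2R,5S,6S)-1-(tert-butoxycarbonyl)-6-methyl-5-(oct-7-enoyloxy)piperidin-2-yl]octanoate (open diene, metathesis precursor) | C=CCCCCCC(=O)O[C@H]1CC[C@@H](CCCCCCCC(=O)O[C@H](C(C)=O)CC[C@H](NC(=O)OC(C)(C)C)C=C)N(C(=O)OC(C)(C)C)[C@H]1C | intermediate
22 | 26-membered di-Boc diolide with (E)-C1'a=C2'a; (3S,6S)a, (2S,3S,6R)b; acetyl on C3a, NHBoc on C6a, N-Boc ring B | O1[C@H](C(C)=O)CC[C@H](NC(=O)OC(C)(C)C)/C=C/CCCCCC(=O)O[C@H]2CC[C@@H](CCCCCCCC1=O)N(C(=O)OC(C)(C)C)[C@H]2C | intermediate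
23 | saturated 26-membered di-Boc diolide; (3S,6R)a, (2S,3S,6R)b; acetyl on C3a, NHBoc on C6a, N-Boc ring B | O1[C@H](C(C)=O)CC[C@H](NC(=O)OC(C)(C)C)CCCCCCCC(=O)O[C@H]2CC[C@@H](CCCCCCCC1=O)N(C(=O)OC(C)(C)C)[C@H]2C | intermediate
24 | ring-A-open diamino ketone; (3S,6R)a, (2S,3S,6R)b; free C6a NH2 and free ring B NH (not isolated) | O1[C@H](C(C)=O)CC[C@H](N)CCCCCCCC(=O)O[C@H]2CC[C@@H](CCCCCCCC1=O)N[C@H]2C | intermediate
25 | target CNP0304114.1: 26-membered diolide of 2-methyl-2,3,4,5-tetrahydropyridine ring A (3S,6R) and 2-methylpiperidine ring B (2S,3S,6R) | CC1=N[C@@H]2CCCCCCCC(=O)O[C@H]3CC[C@@H](CCCCCCCC(=O)O[C@H]1CC2)N[C@H]3C | target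

Total step count: 18 steps.
Longest linear sequence: 16 steps (steps 1 to 5, 7 and 9 to 18, from 1 to 25); steps 6 and 8 are branch steps.

**Steps most likely to fail**

Step 16. Chain growth between molecules may overtake ring closure, or the allylic carbamate alkene may engage so slowly that the catalyst decays or isomerises the terminal alkene first. The fallback forms C1'a=C2'a between two molecules and closes the ring at an ester instead. It sets out from alcohol 19, whose gold-catalysed hydration under the conditions of step 15 should give the keto alcohol (3S,6S)-6-[(tert-butoxycarbonyl)amino]-2-oxooct-7-en-3-yl 8-[(2R,5S,6S)-1-(tert-butoxycarbonyl)-5-hydroxy-6-methylpiperidin-2-yl]octanoate F1. Cross-metathesis of its single vinyl group with excess oct-7-enoic acid 11 (second-generation Grubbs catalyst RuCl2(=CHPh)(PCy3)(H2IMes), CH2Cl2, 40 °C) should then give the seco acid (7E,9S,12S)-9-[(tert-butoxycarbonyl)amino]-12-({8-[(2R,5S,6S)-1-(tert-butoxycarbonyl)-5-hydroxy-6-methylpiperidin-2-yl]octanoyl}oxy)-13-oxotetradec-7-enoic acid F2. Shiina macrolactonisation onto O3b (2-methyl-6-nitrobenzoic anhydride, DMAP, toluene, slow addition at high dilution) comes back to the route at 22.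

Step 7. Without a participating ester the hydration beside the bulky silyl ether may be slow, so that gold-promoted cyclisation of the 1,7-enyne, addition of the carbamate to the alkyne or loss of the silyl group competes. The fallback replaces hydration by hydrosilylation and oxidation. It sets out from alkyne 8: ruthenium-catalysed Markovnikov hydrosilylation ([Cp*Ru(MeCN)3]PF6, (EtO)3SiH, CH2Cl2, 0 °C to rt) should give the α-vinylsilane tert-butyl N-[(3S,6S)-6-[(tert-butyldiphenylsilyl)oxy]-7-(triethoxysilyl)octa-1,7-dien-3-yl]carbamate F3, and Tamao oxidation of the C–Si bond (H2O2, KF, KHCO3, THF/MeOH) gives the enol and hence ketone 10, where the route is rejoined.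

Step 15. On the fully functionalised substrate the gold-activated alkyne may be diverted by 1,2-acyloxy migration, by cyclisation onto one of the two alkenes or by catalyst sequestration at the carbamates. The fallback brings the ketone in ready-made. It sets out from ketone 10 and acid 17: Bu4NF/AcOH on 10 should free the α-hydroxy ketone tert-butyl N-[(3S,6S)-6-hydroxy-7-oxooct-1-en-3-yl]carbamate F4. Steglich esterification of F4 with 17 (DIC, catalytic DMAP, CH2Cl2, 0 °C to limit enolisation) gives the silyl ether (3S,6S)-6-[(tert-butoxycarbonyl)amino]-2-oxooct-7-en-3-yl 8-[(2R,5S,6S)-1-(tert-butoxycarbonyl)-5-[(tert-butyldiphenylsilyl)oxy]-6-methylpiperidin-2-yl]octanoate F5. Desilylation as in step 13 gives the keto alcohol F1 described above, and esterification with 11 as in step 14 comes back to the route at 21.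

**Further compounds**
F1 | step 16 | (3S,6S)-6-[(tert-butoxycarbonyl)amino]-2-oxooct-7-en-3-yl 8-[(2R,5S,6S)-1-(tert-butoxycarbonyl)-5-hydroxy-6-methylpiperidin-2-yl]octanoate | O[C@H]1CC[C@@H](CCCCCCCC(=O)O[C@H](C(C)=O)CC[C@H](NC(=O)OC(C)(C)C)C=C)N(C(=O)OC(C)(C)C)[C@H]1C
F2 | step 16 | (7E,9S,12S)-9-[(tert-butoxycarbonyl)amino]-12-({8-[(2R,5S,6S)-1-(tert-butoxycarbonyl)-5-hydroxy-6-methylpiperidin-2-yl]octanoyl}oxy)-13-oxotetradec-7-enoic acid | O[C@H]1CC[C@@H](CCCCCCCC(=O)O[C@H](C(C)=O)CC[C@H](NC(=O)OC(C)(C)C)/C=C/CCCCCC(=O)O)N(C(=O)OC(C)(C)C)[C@H]1C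
F3 | step 7 | tert-butyl N-[(3S,6S)-6-[(tert-butyldiphenylsilyl)oxy]-7-(triethoxysilyl)octa-1,7-dien-3-yl]carbamate | C=C[C@H](CC[C@H](O[Si](c1ccccc1)(c1ccccc1)C(C)(C)C)C(=C)[Si](OCC)(OCC)OCC)NC(=O)OC(C)(C)C
F4 | step 15 | tert-butyl N-[(3S,6S)-6-hydroxy-7-oxooct-1-en-3-yl]carbamate | C=C[C@H](CC[C@H](O)C(C)=O)NC(=O)OC(C)(C)C
F5 | step 15 | (3S,6S)-6-[(tert-butoxycarbonyl)amino]-2-oxooct-7-en-3-yl 8-[(2R,5S,6S)-1-(tert-butoxycarbonyl)-5-[(tert-butyldiphenylsilyl)oxy]-6-methylpiperidin-2-yl]octanoate | CC(C)(C)[Si](c1ccccc1)(c1ccccc1)O[C@H]1CC[C@@H](CCCCCCCC(=O)O[C@H](C(C)=O)CC[C@H](NC(=O)OC(C)(C)C)C=C)N(C(=O)OC(C)(C)C)[C@H]1C
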